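**Strategy.** Everything rests on reading the target as an acyloin: in the cyclohexenedione ring the enol carbon C5 (a ketone carbon in tautomeric terms) is bonded to the tertiary carbinol C6. That C5–C6 bond is made by an enantioselective carbene-catalysed crossed aldehyde–ketone benzoin cyclisation, which in one operation closes the six-membered carbocycle and sets the only stereocentre from an achiral precursor. The precursor is a 3-isopropylisoxazole-4-carbaldehyde whose 5-position carries the gem-diprenyl carbon and a prenyl 1,2-diketone. The isoxazole is a flat, non-enolisable mask for the acyl enol dione array (C3, C4 and the isobutyryl carbonyl); reductive N–O cleavage and hydrolysis at the end unveil the enolised triketone.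

Key step: step 8

Assumption: the (5aS,10bR) antipode of the aminoindanol-derived triazolium salt is taken to deliver the (5S) ketol 17; if the sense of induction proves opposite, the (5aR,10bS) salt is used in the same way.

**Step 1**
Reactants: 1 5-methylhex-4-enoic acid; 2 N,O-dimethylhydroxylamine hydrochloride
Product: 4 N-methoxy-N,5-dimethylhex-4-enamide, via acyl imidazole 3 (not isolated)
Conditions: CDI, CH2Cl2, 0 → 23 °C; then 2, 23 °C
Reagents that add atoms: 1,1'-carbonyldiimidazole, O=C(n1ccnc1)n1ccnc1 (imidazole ring of intermediate 3 only)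
Why: Activation of the acid as its acyl imidazole followed by aminolysis should give the Weinreb amide (CDI amidation), with the trisubstituted alkene untouched.

**Step 2**
Reactants: 5 2-methylpropanal oxime; 6 ethyl acetoacetate
Product: 9 ethyl 3-isopropyl-5-methylisoxazole-4-carboxylate, via N-hydroxy-2-methylpropanimidoyl chloride 7 (not isolated), via 2-methylpropanenitrile oxide 8 (not isolated)
Conditions: NCS, DMF, 23 °C; then 6, NaOEt, EtOH, 0 → 23 °C
Reagents that add atoms: N-chlorosuccinimide, O=C1CCC(=O)N1Cl (chlorine of intermediate 7 only)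
Why: The nitrile oxide released from the hydroximoyl chloride should be attacked through carbon by the β-keto ester enolate, and the oxime oxygen then condenses with the ketone (not the ester) carbonyl, the regioselective nitrile oxide/1,3-dicarbonyl cyclocondensation to a 5-methylisoxazole-4-carboxylate.

**Step 3**
Reactants: 9 ethyl 3-isopropyl-5-methylisoxazole-4-carboxylate; 4 N-methoxy-N,5-dimethylhex-4-enamide
Product: 10 ethyl 3-isopropyl-5-(6-methyl-2-oxohept-5-en-1-yl)isoxazole-4-carboxylate
Conditions: LiN(iPr)2, THF, −78 °C; then 4, −78 → −20 °C; aq. NH4Cl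
Reagents that add atoms: none
Why: The 5-methyl group is vinylogous to the 4-ester and should be deprotonated selectively (lateral metalation); the dienolate is C-acylated by the Weinreb amide, whose chelated adduct prevents over-addition.

**Step 4**
Reactants: 10 ethyl 3-isopropyl-5-(6-methyl-2-oxohept-5-en-1-yl)isoxazole-4-carboxylate; 11 prenyl bromide (1-bromo-3-methylbut-2-ene)
Product: 13 ethyl 5-[2,10-dimethyl-5-(3-methylbut-2-en-1-yl)-6-oxoundeca-2,9-dien-5-yl]-3-isopropylisoxazole-4-carboxylate, via mono-prenyl keto ester 12 (not isolated)
Conditions: NaH (2.3 equiv), 11 (2.6 equiv), THF, 0 → 40 °C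
Reagents that add atoms: none
Why: The methylene flanked by the ketone and the ester-bearing isoxazole is by far the most acidic site, so two successive enolate C-alkylations with the allylic bromide should build the quaternary gem-diprenyl carbon.

**Step 5**
Reactants: 13 the gem-diprenyl keto ester
Product: 14 ethyl 5-[7-hydroxy-2,10-dimethyl-5-(3-methylbut-2-en-1-yl)-6-oxoundeca-2,9-dien-5-yl]-3-isopropylisoxazole-4-carboxylate (racemic)
Conditions: NaN(SiMe3)2, THF, −78 °C; then 2-(benzenesulfonyl)-3-phenyloxaziridine, −78 °C; aq. NH4Cl
Reagents that add atoms: 2-(benzenesulfonyl)-3-phenyloxaziridine, O=S(=O)(c1ccccc1)N1OC1c1ccccc1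
Why: The ketone can enolise only toward its CH2, and the sodium enolate, kept at −78 °C so that Claisen closure onto the ester stays slow, should be hydroxylated by the N-sulfonyloxaziridine (Davis oxidation); the racemic carbinol centre is erased in step 7.

**Step 6**
Reactants: 14 the α-hydroxy keto ester
Product: 15 5-[4-(hydroxymethyl)-3-isopropylisoxazol-5-yl]-2,10-dimethyl-5-(3-methylbut-2-en-1-yl)undeca-2,9-diene-6,7-diol (mixture of diastereomers)
Conditions: LiAlH4, THF, 0 °C
Reagents that add atoms: none
Why: Hydride reduction should take the ester to the primary alcohol and the ketone to the secondary alcohol while the 3,5-disubstituted isoxazole survives at 0 °C; the diastereomer mixture is of no consequence because both carbinol centres are oxidised next.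

**Step 7**
Reactants: 15 the triol
Product: 16 5-[2,10-dimethyl-5-(3-methylbut-2-en-1-yl)-6,7-dioxoundeca-2,9-dien-5-yl]-3-isopropylisoxazole-4-carbaldehyde (achiral)
Conditions: (COCl)2, DMSO, CH2Cl2, −78 °C; then Et3N, −78 → −40 °C; cold pH 7 buffer
Reagents that add atoms: none
Why: In the Swern oxidation all three hydroxyls are activated before base is added, so aldehyde and free alcohol never coexist (no lactol), and the vicinal diol should go to the 1,2-diketone without C–C cleavage while the heteroaryl carbinol goes to the aldehyde.

**Step 8**
Reactants: 16 the isoxazole keto-aldehyde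
Product: 17 (5S)-5-hydroxy-3-isopropyl-5,7,7-tris(3-methylbut-2-en-1-yl)-1,2-benzoxazole-4,6(5H,7H)-dione
Conditions: (5aS,10bR)-2-(pentafluorophenyl)-5a,10b-dihydro-4H,6H-indeno[2,1-b][1,2,4]triazolo[4,3-d][1,4]oxazin-2-ium tetrafluoroborate (15 mol %), KN(SiMe3)2 (12 mol %), toluene, 0 → 23 °C
Reagents that add atoms: none
Why: The triazolylidene adds to the only aldehyde, the non-enolisable isoxazole-4-carbaldehyde, proton transfer gives the Breslow intermediate, and its nucleophilic carbon attacks the prenyl-bearing carbonyl of the 1,2-diketone before the carbene is released from the α-ketol. The closest known reaction type is the enantioselective intramolecular crossed aldehyde–ketone benzoin cyclisation of isoxazole keto-aldehydes with aminoindanol-derived triazolium salts. The six-membered carbocycle closes in the 6-exo-trig mode. The new tertiary carbinol centre is set by the catalyst: the indane wall shields one face of the enaminol, so only one face of the ketone is presented in the hydrogen-bonded transition state. The step needs site selectivity between the two ketones and freedom from enolisation; the distal carbonyl is the only one that gives a six-membered ring, whereas the proximal one is neopentylic and would give a strained five-membered ring. Using slightly less base than azolium salt leaves no free base to move the skipped double bond into conjugation.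

**Step 9**
Reactants: 17 the isoxazole-fused ketol
Product: 19 (6R)-5,6-dihydroxy-2,2,6-tris(3-methylbut-2-en-1-yl)-4-(2-methylpropanoyl)cyclohex-4-ene-1,3-dione, via enaminotrione 18 (not isolated)
Conditions: Mo(CO)6, MeCN/H2O, 80 °C; then 1 M aq. HCl, THF, 40 °C
Reagents that add atoms: water, O
Why: Zerovalent molybdenum should cleave the weak N–O bond reductively without touching alkenes or ketones, and aqueous acid then hydrolyses the vinylogous amide to the isobutyryl carbonyl (isoxazole unmasking of a 2-acylcyclohexane-1,3-dione), the triketone resting as the chelated enol; the carbinol centre is untouched and its descriptor changes from S to R only through the change in substituent priorities.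

**Compound list**
1 | 5-methylhex-4-enoic acid | CC(C)=CCCC(=O)O | starting material
2 | N,O-dimethylhydroxylamine hydrochloride | CNOC.Cl | starting material
3 | 1-(5-methylhex-4-enoyl)imidazole | CC(C)=CCCC(=O)n1ccnc1 | intermediate (not isolated)
4 | N-methoxy-N,5-dimethylhex-4-enamide | CC(C)=CCCC(=O)N(C)OC | intermediate
5 | 2-methylpropanal oxime | CC(C)C=NO | starting material
6 | ethyl acetoacetate | CCOC(=O)CC(C)=O | starting material
7 | N-hydroxy-2-methylpropanimidoyl chloride | CC(C)C(Cl)=NO | intermediate (not isolated)
8 | 2-methylpropanenitrile oxide | CC(C)C#[N+][O-] | intermediate (not isolated)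
9 | ethyl 3-isopropyl-5-methylisoxazole-4-carboxylate | CCOC(=O)c1c(C)onc1C(C)C | intermediate
10 | ethyl 3-isopropyl-5-(6-methyl-2-oxohept-5-en-1-yl)isoxazole-4-carboxylate | CCOC(=O)c1c(CC(=O)CCC=C(C)C)onc1C(C)C | intermediate
11 | prenyl bromide (1-bromo-3-methylbut-2-ene) | CC(C)=CCBr | starting material
12 | ethyl 5-(2,10-dimethyl-6-oxoundeca-2,9-dien-5-yl)-3-isopropylisoxazole-4-carboxylate (racemic) | CCOC(=O)c1c(C(CC=C(C)C)C(=O)CCC=C(C)C)onc1C(C)C | intermediate (not isolated)
13 | ethyl 5-[2,10-dimethyl-5-(3-methylbut-2-en-1-yl)-6-oxoundeca-2,9-dien-5-yl]-3-isopropylisoxazole-4-carboxylate | CCOC(=O)c1c(C(CC=C(C)C)(CC=C(C)C)C(=O)CCC=C(C)C)onc1C(C)C | intermediate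
14 | ethyl 5-[7-hydroxy-2,10-dimethyl-5-(3-methylbut-2-en-1-yl)-6-oxoundeca-2,9-dien-5-yl]-3-isopropylisoxazole-4-carboxylate (racemic) | CCOC(=O)c1c(C(CC=C(C)C)(CC=C(C)C)C(=O)C(O)CC=C(C)C)onc1C(C)C | intermediate
15 | 5-[4-(hydroxymethyl)-3-isopropylisoxazol-5-yl]-2,10-dimethyl-5-(3-methylbut-2-en-1-yl)undeca-2,9-diene-6,7-diol (diastereomer mixture) | OCc1c(C(CC=C(C)C)(CC=C(C)C)C(O)C(O)CC=C(C)C)onc1C(C)C | intermediate
16 | 5-[2,10-dimethyl-5-(3-methylbut-2-en-1-yl)-6,7-dioxoundeca-2,9-dien-5-yl]-3-isopropylisoxazole-4-carbaldehyde | O=Cc1c(C(CC=C(C)C)(CC=C(C)C)C(=O)C(=O)CC=C(C)C)onc1C(C)C | intermediate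
17 | (5S)-5-hydroxy-3-isopropyl-5,7,7-tris(3-methylbut-2-en-1-yl)-1,2-benzoxazole-4,6(5H,7H)-dione | CC(C)=CCC1(CC=C(C)C)c2onc(C(C)C)c2C(=O)[C@](O)(CC=C(C)C)C1=O | intermediate
18 | (2Z,6S)-2-(1-amino-2-methylpropylidene)-6-hydroxy-4,4,6-tris(3-methylbut-2-en-1-yl)cyclohexane-1,3,5-trione (drawn as Z; the exocyclic geometry equilibrates by tautomerism) | CC(C)=CCC1(CC=C(C)C)C(=O)/C(=C(/N)C(C)C)C(=O)[C@](O)(CC=C(C)C)C1=O | intermediate (not isolated)
19 | (6R)-5,6-dihydroxy-2,2,6-tris(3-methylbut-2-en-1-yl)-4-(2-methylpropanoyl)cyclohex-4-ene-1,3-dione | CC(C)=CCC1(CC=C(C)C)C(=O)C(C(=O)C(C)C)=C(O)[C@](O)(CC=C(C)C)C1=O | target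

**Step count.** Total: 9 steps. Longest linear sequence: 8 steps (steps 2 to 9, from 5 and 6); step 1 is a one-step side branch.

**Steps most likely to fail**

Step 8. The skipped enone of the 1,2-diketone may enolise and move into conjugation before the Breslow intermediate adds, carbene addition to the doubly ortho-substituted aldehyde may be slow, or facial selectivity at the ketone may be poor. The fallback sets out from 13 and comes back at 17. The same ring bond is closed by a Claisen (Dieckmann-type) condensation of the ketone enolate onto the 4-ester (KOtBu, THF, 0 → 23 °C), which should give 3-isopropyl-5,7,7-tris(3-methylbut-2-en-1-yl)-1,2-benzoxazole-4,6(5H,7H)-dione F1. Its potassium enolate (KN(SiMe3)2, THF, −78 °C) is then hydroxylated with an enantiopure [(8,8-dichlorocamphoryl)sulfonyl]oxaziridine, the antipode of the reagent being chosen for the 5S configuration (reagent-controlled Davis oxidation). This should give 17 and by-passes steps 5 to 8.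

Step 9. Hydrolysis of the chelated vinylogous amide may stall, and the acid needed to force it may drive cyclisation of a prenyl group onto the enol oxygen or an acyloin ring contraction of the free carbinol. The fallback sets out from 13 and comes back at 19, with unmasking placed before carbinol formation. The benzoxazoledione F1, made from 13 as in the fallback above, carries no carbinol and tolerates forcing conditions. Mo(CO)6 in wet MeCN should open it to 2-(1-amino-2-methylpropylidene)-4,4,6-tris(3-methylbut-2-en-1-yl)cyclohexane-1,3,5-trione F2. This is hydrolysed (2 M aq. HCl, dioxane, 60 °C, or aq. NaOH followed by acidification) to colupulone F3. Hydroxylation of the potassium enolate of F3 at the prenyl-bearing ring carbon with the same enantiopure N-sulfonyloxaziridine should then give 19 directly.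

Step 4. The crowded enolate may be O-prenylated in the second alkylation, or the reaction may stall at the mono-prenyl stage 12. The fallback sets out from 10 and comes back at 13 by Tsuji–Trost allylation: methyl 3-methylbut-2-en-1-yl carbonate (2.5 equiv), Pd(PPh3)4 (5 mol %), THF, 40 °C. Any O-allylated material is re-ionised by zerovalent palladium and funnelled to the C-allylated product. The soft carbanion attacks the unsubstituted terminus of the π-prenyl complex, so linear prenyl groups result. The only compound on the way is 12.

**Further compounds**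
F1 | step 8 | 3-isopropyl-5,7,7-tris(3-methylbut-2-en-1-yl)-1,2-benzoxazole-4,6(5H,7H)-dione (racemic, enolisable) | CC(C)=CCC1(CC=C(C)C)c2onc(C(C)C)c2C(=O)C(CC=C(C)C)C1=O
F2 | step 9 | 2-(1-amino-2-methylpropylidene)-4,4,6-tris(3-methylbut-2-en-1-yl)cyclohexane-1,3,5-trione | CC(C)=CCC1(CC=C(C)C)C(=O)C(=C(N)C(C)C)C(=O)C(CC=C(C)C)C1=O
F3 | step 9 | colupulone, 3,5-dihydroxy-2-(2-methylpropanoyl)-4,6,6-tris(3-methylbut-2-en-1-yl)cyclohexa-2,4-dien-1-one | CC(C)=CCC1(CC=C(C)C)C(=O)C(C(=O)C(C)C)=C(O)C(CC=C(C)C)=C1O
F0 | step 4 | none | none
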